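## Structural features

The target is 8-(3,4-dimethoxyphenyl)-2,6-dimethoxy-1,4-naphthoquinone. A benzenoid ring A (C4a–C8a, methoxy on C6) is fused to a quinone ring B (C1=O, C2–OMe, C3–H, C4=O), and the dimethoxyphenyl ring C is joined by a single biaryl bond at C8, peri to the C1 carbonyl. There is no stereocentre, and the C8–C1′ axis has only hydrogens at the ortho positions of ring C, so it rotates freely. The one stereocentre met on the way (C4 as a carbinol) is transient and is carried as the racemate. The fragile groups are the C2 methoxy, which is part of a vinylogous ester with the C4 carbonyl and is displaced by hydroxide or amines, the easily reduced quinone, and three electron-rich methoxyarene units that do not tolerate strong oxidants. The real difficulty is regiochemical: ring A carries three contiguous carbon substituents (aryl on C8, C1 on C8a, C4 on C4a) plus the C6 methoxy, and the single methoxy of ring B must sit on C2, next to the carbonyl that is peri to ring C, and not on C3. The key step exploits the fact that C2=C3 is the only C=C of ring B and lies between two oxygenated carbons, C1 and C4. Each of these can be built as a separate ortho arm on ring A: C1 as the carbonyl of an alpha-methoxy enone that already carries the C2 methoxy, and C4 as a protected vinyl carbinol. A 4-oxygenated 4H-naphthalen-1-one with hydrogen on C4 is the keto tautomer of a naphthalene-1,4-diol, so the ring-closed product already stands at the hydroquinone oxidation level.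

## Logic of the disconnections

19 to 16. No skeletal bond is cut. The quinone is taken back to 16 by placing a silyl ether on the C4 oxygen and adding two hydrogens. The reason is that 17, the desilylated form of 16, is the keto tautomer of 18, so 16 already holds the full skeleton at the hydroquinone level. The gain is that the sensitive quinone appears only in the last operation. The forward step must desilylate and oxidize by two electrons without exposing the C2 vinylogous ester of 19 to base.

16 to 15. The C2=C3 double bond is cut by retro-metathesis. This is the only C=C of ring B, and opening it removes the ring and leaves two independent ortho arms on ring A, with the C2 methoxy already fixed on the C1 arm. The forward step needs a ruthenium carbene that loads on the vinyl group and closes onto a hindered 1,1-disubstituted alkene. It also needs the C4 oxygen capped, so that the C1 ketone stays open-chain.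

15 to 13. The O–Si bond is cut. This exposes the gamma-hydroxy ketone 14, which is the ring-chain tautomer of 13, so the protecting group is removed from the analysis without touching the skeleton. The forward silylation must take the secondary carbinol of the open form and leave the tertiary hemiketal hydroxyl alone, under non-acidic conditions.

13 to 10 and 11. The C1–C2 bond is cut. The acyl carbon C1 is traced to a lactone carbonyl and C2 to the alpha-carbon of an enol ether, which 12 delivers as a nucleophile. Both arms of 13 collapse into one five-membered lactone, and the methoxyvinyl unit comes from a two-carbon feedstock. The forward addition must stop after one equivalent and must be faster than proton abstraction at the lactone C–H.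

10 to 7 and 8. The C3–C4 bond and the lactone C1–O bond are cut. C4 is traced to an aldehyde and the lactone to a tertiary amide, by way of 9. This leaves ring A with two differentiated carbonyl groups at different oxidation levels. The Grignard reagent must attack the aldehyde only, and the later acyl transfer from nitrogen to oxygen must not ionize the benzylic, allylic carbinol.

7 to 5. The C4a–C4 bond is cut. The amide that will become C1 is used to direct metalation to the only free position ortho to it, through 6. This removes the third contiguous substituent of ring A. The forward step needs kinetic lithiation ortho to the amide in the presence of three methoxy directors.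

5 to 3 and 4. The biaryl bond C8–C1′ is cut. Ring C is bought intact as a boronic acid and ring A as an ortho-bromo amide. The forward step is a cross-coupling at a bromide flanked by the bulky carboxamide.

3 to 1. The amide C–N bond is cut, through 2. This reaches a commercial acid that already places bromine, the carboxyl carbon and the methoxy group at C8, C8a and C6. The forward step is a routine amidation. It is placed before the coupling so that no acyl chloride is ever generated next to ring C.

## Other disconnections considered

Alternative 1: The cut goes through ring A at C7–C8 and C5–C6, and ring B is carried as a pre-formed trimethoxybenzene. In the forward direction the ortho-quinoid lactone A1 would add the alkyne A2 across its two pyranone termini in a Diels–Alder reaction. The bridged adduct would then expel its lactone bridge by decarboxylative cycloreversion to give the naphthalene A3. One oxidative demethylation of the C1/C4 methoxy pair (for example with (NH4)2Ce(NO3)6) would then lead to the target.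
- In favour: it is convergent, it is driven by gas loss and aromatization, and its product is a robust aromatic compound.
- In favour: polar matching (nucleophilic CH of A2 with the oxygen-bearing terminus of A1) points to the required C6 methoxy.
- Against: that regiochemistry is an electronic bet with no tether behind it, and an electron-rich ynol ether is a poor partner for an electron-rich diene.
- Against: A1 must be generated and trapped in situ after its own multistep preparation, and A2 is a volatile, unstable reagent that has to be made.
- Against: the final oxidation must pick the para pair out of a 1,2,4-trimethoxy ring without touching ring C.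
- Comparison: Alternative 1 is the better on convergence and on the stability of the key-step product (an arene against a tautomerizable dienone). It is about the equal on the number of operations after the key step. The chosen plan is the better on regiochemical certainty, since every position follows from the starting acid, the amide-directed metalation and the tether, and on reagent availability.

Alternative 2: The cut removes three bonds of ring A (C4a–C8a, C5–C6, C7–C8) and so dismantles rings A and B at once. In the forward direction RhCl(PPh3)3 or Cp*RuCl(cod) would cyclotrimerize the tethered diyne A4 with the alkyne A2 to give the dihydronaphthoquinone A5. A5 is the diketo tautomer of 18 and would need only enolization and oxidation.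
- In favour: it gives the largest gain in complexity per step, it is fully atom-economical, and on paper it is the shortest route.
- Against: A4 is a bis-ynone with a beta-methoxy 1,4-diketone, prone to conjugate addition and to loss of methanol; the same elimination in A5 would give the quinone without its C2 methoxy.
- Against: the orientation of A2 in the metallacycle (methoxy on C6 or on C7) has no controlling element.
- Against: the stereocentre at C2 of A4 and A5 is erased on the way to the quinone, so its (S) descriptor buys nothing and no enantioselective step would be rewarded.
- Comparison: Alternative 2 is the better on step economy and ring-forming power, and the equal in its final oxidation. The chosen plan is the better on substrate stability and on regiocontrol, and its key step forms one bond whose position cannot vary.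

Alternative 3: The cut is in ring C, at C1′–C2′ and C5′–C6′, with rings A and B carried as a complete tetramethoxynaphthalene. In the forward direction the nitroalkene A6 would act as dienophile toward the symmetrical diene A7 to give the trans cyclohexene A8. Loss of nitrous acid and dehydrogenation would aromatize ring C to A3, and the oxidative demethylation of Alternative 1 would finish. A correction to the structure is needed here: counted from its point of attachment, the naphthyl unit of A8 carries its methoxy groups on C3, C5, C7 and C8. The name that matches the 1,2,4,6-tetramethoxy pattern of A6 is therefore trans-1,2-dimethoxy-4-nitro-5-(3,5,7,8-tetramethoxynaphthalen-1-yl)cyclohexene; a 2,3,5,7 locant set would describe a different compound.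
- In favour: a nitroalkene with an electron-rich diene is a predictable normal-demand cycloaddition, and the symmetry of A7 removes any regiochemical question in ring C.
- Against: it constructs the one ring that can be bought intact, and it presupposes a separate solution for rings A and B and for a selective C8 formylation.
- Against: the dienophile is peri-hindered by the C1 methoxy, and A7 is an acid-labile bis-enol ether.
- Against: both stereocentres of A8 are destroyed on aromatization, and three further operations follow the key step.
- Comparison: Alternative 3 is the better on the mechanistic predictability of the bond-forming event itself, and the equal on ring C regiochemistry. The chosen plan is clearly the better on step economy and on structural logic, because it spends its key step on ring B, where the regiochemical problem lies.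

Key step: step 7

Remark on the chemistry: the only stereocentres met en route (the C4 carbinol carbon, and the hemiketal carbon of 13) are erased in the last step. All such intermediates are therefore planned as racemates; the SMILES show one enantiomer for bookkeeping, and 13 is written with its hemiketal carbon unspecified.

## Route

Step 1
Reactants: 1 2-bromo-4-methoxybenzoic acid
Product: 3 2-bromo-N,N-diethyl-4-methoxybenzamide, via acid chloride 2 (not isolated)
Conditions: SOCl2, DMF (cat.), PhMe, 70 °C; then Et2NH, Et3N, CH2Cl2, 0 °C to rt
Reagents that add atoms: diethylamine, CCNCC
Why: Acid chloride formation followed by aminolysis is routine and installs the directing group for step 3; doing it before the cross-coupling means that no acyl chloride is ever generated beside the electron-rich ring C, so a Friedel–Crafts closure to a fluorenone cannot intervene.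

Step 2
Reactants: 3 2-bromo-N,N-diethyl-4-methoxybenzamide; 4 3,4-dimethoxyphenylboronic acid
Product: 5 N,N-diethyl-2-(3,4-dimethoxyphenyl)-4-methoxybenzamide
Conditions: Pd(PPh3)4 (3 mol %), Na2CO3 (2 M aq), DME, 85 °C
Reagents that add atoms: none
Why: Suzuki–Miyaura coupling: zerovalent palladium inserts into the C–Br bond, the boronate transmetalates and reductive elimination forms the C8–C1′ bond; ortho-bromo tertiary benzamides are standard partners and the amide and ethers are inert.

Step 3
Reactants: 5 N,N-diethyl-2-(3,4-dimethoxyphenyl)-4-methoxybenzamide
Product: 7 N,N-diethyl-2-(3,4-dimethoxyphenyl)-6-formyl-4-methoxybenzamide, via ortho-lithiated amide 6 (not isolated)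
Conditions: s-BuLi, TMEDA, THF, −78 °C; then DMF, −78 °C to rt; aq NH4Cl
Reagents that add atoms: N,N-dimethylformamide, CN(C)C=O
Why: Directed ortho-metalation: the tertiary amide outranks the methoxy groups as a director and has one free ortho position, so kinetic lithiation at −78 °C should occur there before any remote lithiation on ring C; formylation of the aryllithium with DMF supplies the future C4.

Step 4
Reactants: 7 N,N-diethyl-2-(3,4-dimethoxyphenyl)-6-formyl-4-methoxybenzamide; 8 vinylmagnesium bromide
Product: 10 7-(3,4-dimethoxyphenyl)-5-methoxy-3-vinyl-3H-isobenzofuran-1-one (racemic), via hydroxy amide 9 (not isolated)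
Conditions: THF, −78 to 0 °C; aq NH4Cl; then TsOH·H2O (1.1 equiv), PhMe, 60 °C
Reagents that add atoms: none
Why: Grignard 1,2-addition takes the aldehyde only, since the twisted, doubly ortho-substituted diethylamide is inert to it; the gamma-hydroxy amide then lactonizes under acid by N-to-O acyl transfer with loss of diethylamine (the classical phthalide synthesis from ortho-functionalized benzamides). The new carbinol centre forms without control, which is immaterial because C4 returns to sp2 in step 8.

Step 5
Reactants: 10 7-(3,4-dimethoxyphenyl)-5-methoxy-3-vinyl-3H-isobenzofuran-1-one (racemic); 11 methyl vinyl ether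
Product: 13 7-(3,4-dimethoxyphenyl)-5-methoxy-1-(1-methoxyvinyl)-3-vinyl-1,3-dihydroisobenzofuran-1-ol (racemic; both hemiketal epimers), via 1-methoxyvinyllithium 12 (not isolated)
Conditions: 11, t-BuLi, THF, −78 to 0 °C; then 10, THF, −78 °C; aq NH4Cl at −78 °C, then rt
Reagents that add atoms: none
Why: Alpha-lithiation of the enol ether gives an acyl-anion equivalent that adds to the lactone carbonyl; at −78 °C the tetrahedral lithium lactolate persists, so the reaction should stop after one addition, as in the classical additions of organolithiums to 3-substituted phthalides. The hemiketal carbon forms as both epimers, which is irrelevant, and the neutral quench avoids acid-triggered dehydration toward an isobenzofuran.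

Step 6
Reactants: 13 7-(3,4-dimethoxyphenyl)-5-methoxy-1-(1-methoxyvinyl)-3-vinyl-1,3-dihydroisobenzofuran-1-ol (racemic; both hemiketal epimers)
Product: 15 1-[2-(1-(tert-butyldimethylsilyloxy)allyl)-6-(3,4-dimethoxyphenyl)-4-methoxyphenyl]-2-methoxyprop-2-en-1-one (racemic), via open-chain hydroxy ketone 14 (not isolated)
Conditions: TBSCl, imidazole, DMAP (cat.), DMF, rt (crude 13, no chromatography beforehand)
Reagents that add atoms: tert-butyldimethylsilyl chloride, CC(C)(C)[Si](C)(C)Cl
Why: Imidazole-mediated silylation under ring-chain equilibrium: only the open tautomer has a secondary carbinol, and the tertiary, crowded hemiketal hydroxyl of the closed form is not silylated under these conditions, so the equilibrium should drain through the open form to the silyl ether. The basic medium also keeps the lactol from dehydrating.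

Step 7
Reactants: 15 1-[2-(1-(tert-butyldimethylsilyloxy)allyl)-6-(3,4-dimethoxyphenyl)-4-methoxyphenyl]-2-methoxyprop-2-en-1-one (racemic)
Product: 16 4-(tert-butyldimethylsilyloxy)-8-(3,4-dimethoxyphenyl)-2,6-dimethoxy-4H-naphthalen-1-one (racemic)
Conditions: second-generation Grubbs catalyst (H2IMes)(PCy3)Cl2Ru=CHPh (10 mol %), 1,4-benzoquinone (10 mol %), PhMe (0.005 M), 80 °C, Ar sparge
Reagents that add atoms: none
Why: Ring-closing olefin metathesis by the Chauvin sequence: after phosphine loss the ruthenium benzylidene exchanges with the only monosubstituted alkene, the vinyl group of the silyloxy carbinol arm, to place a ruthenium alkylidene on C3; this adds across the 1,1-disubstituted alkene of the alpha-methoxy enone arm to a ruthenacyclobutane, whose cycloreversion forms C2=C3 and leaves Ru=CH2, which carries the chain and sheds the two CH2 termini as ethylene. The closest known reaction type is the ring-closing metathesis of ortho-dialkenyl arenes to naphthalene-level rings, including closures onto enol-ether and 2-alkoxyacrylate-type alkenes. Ring B is closed as a six-membered ring in the ordinary ring-closing mode, both new alkene carbons ending inside the ring, and the ortho placement of the two arms on ring A supplies the proximity. No stereocentre is created, and the racemic C4 centre is a spectator. The selectivity needed is chemoselective initiation at the vinyl group followed by closure onto the hindered alkene; it is secured by there being a single monosubstituted alkene and by the tether, since the acyl- and methoxy-substituted alkene is too hindered and too electron-poor to load the catalyst by itself. Because the methoxy-bearing carbon is the internal carbon of that alkene, the fragment expelled is a methylidene and not a heteroatom-stabilized Fischer-type carbene, so the catalyst should turn over. The silyl ether is essential: it keeps C1 as a free ketone, whereas the unprotected carbinol would sit as lactol 13, in which ring closure would demand a strained oxa-bridged alkene. High dilution and an argon sweep that removes ethylene disfavour intermolecular metathesis, and the benzoquinone additive suppresses ruthenium hydride migration of the allylic double bond.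

Step 8
Reactants: 16 4-(tert-butyldimethylsilyloxy)-8-(3,4-dimethoxyphenyl)-2,6-dimethoxy-4H-naphthalen-1-one (racemic)
Product: 19 8-(3,4-dimethoxyphenyl)-2,6-dimethoxynaphthalene-1,4-dione (the target), via free carbinol 17 (not isolated), via naphthohydroquinone 18 (not isolated)
Conditions: Bu4NF, THF, 0 °C; AcOH; then MnO2, CH2Cl2, rt
Reagents that add atoms: none
Why: Fluoride cleaves the Si–O bond; the liberated C4 carbinol is the keto tautomer of a naphthalene-1,4-diol and should aromatize by base-mediated proton shift, after which MnO2 performs the two-electron hydroquinone-to-quinone oxidation (it would equally oxidize any untautomerized benzylic, allylic carbinol to the same product). Neutralizing with AcOH before the oxidant is added keeps hydroxide and fluoride away from the C2 vinylogous ester of the quinone.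

## Compound list

1 | 2-bromo-4-methoxybenzoic acid | COc1ccc(C(=O)O)c(Br)c1 | starting material
2 | 2-bromo-4-methoxybenzoyl chloride | COc1ccc(C(=O)Cl)c(Br)c1 | intermediate
3 | 2-bromo-N,N-diethyl-4-methoxybenzamide | CCN(CC)C(=O)c1ccc(OC)cc1Br | intermediate
4 | 3,4-dimethoxyphenylboronic acid | COc1ccc(B(O)O)cc1OC | starting material
5 | N,N-diethyl-2-(3,4-dimethoxyphenyl)-4-methoxybenzamide | CCN(CC)C(=O)c1ccc(OC)cc1-c1ccc(OC)c(OC)c1 | intermediate
6 | [2-(diethylcarbamoyl)-3-(3,4-dimethoxyphenyl)-5-methoxyphenyl]lithium | CCN(CC)C(=O)c1c([Li])cc(OC)cc1-c1ccc(OC)c(OC)c1 | intermediate
7 | N,N-diethyl-2-(3,4-dimethoxyphenyl)-6-formyl-4-methoxybenzamide | CCN(CC)C(=O)c1c(C=O)cc(OC)cc1-c1ccc(OC)c(OC)c1 | intermediate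
8 | vinylmagnesium bromide | C=C[Mg]Br | starting material
9 | N,N-diethyl-2-(3,4-dimethoxyphenyl)-6-(1-hydroxyprop-2-en-1-yl)-4-methoxybenzamide (racemic, one enantiomer drawn) | CCN(CC)C(=O)c1c([C@@H](O)C=C)cc(OC)cc1-c1ccc(OC)c(OC)c1 | intermediate
10 | 7-(3,4-dimethoxyphenyl)-5-methoxy-3-vinyl-3H-isobenzofuran-1-one (racemic, one enantiomer drawn) | O=C1O[C@@H](C=C)c2cc(OC)cc(-c3ccc(OC)c(OC)c3)c21 | intermediate
11 | methyl vinyl ether | C=COC | starting material
12 | 1-methoxyvinyllithium | [Li]C(=C)OC | intermediate
13 | 7-(3,4-dimethoxyphenyl)-5-methoxy-1-(1-methoxyvinyl)-3-vinyl-1,3-dihydroisobenzofuran-1-ol (racemic, both hemiketal epimers, C3 drawn as one enantiomer) | OC1(C(=C)OC)O[C@@H](C=C)c2cc(OC)cc(-c3ccc(OC)c(OC)c3)c21 | intermediate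
14 | 1-[2-(3,4-dimethoxyphenyl)-6-(1-hydroxyallyl)-4-methoxyphenyl]-2-methoxyprop-2-en-1-one (racemic, one enantiomer drawn) | C=C(OC)C(=O)c1c(-c2ccc(OC)c(OC)c2)cc(OC)cc1[C@@H](O)C=C | intermediate
15 | 1-[2-(1-(tert-butyldimethylsilyloxy)allyl)-6-(3,4-dimethoxyphenyl)-4-methoxyphenyl]-2-methoxyprop-2-en-1-one (racemic, one enantiomer drawn) | C=C(OC)C(=O)c1c(-c2ccc(OC)c(OC)c2)cc(OC)cc1[C@@H](O[Si](C)(C)C(C)(C)C)C=C | intermediate
16 | 4-(tert-butyldimethylsilyloxy)-8-(3,4-dimethoxyphenyl)-2,6-dimethoxy-4H-naphthalen-1-one (racemic, one enantiomer drawn) | COC1=C[C@H](O[Si](C)(C)C(C)(C)C)c2cc(OC)cc(-c3ccc(OC)c(OC)c3)c2C1=O | intermediate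
17 | 8-(3,4-dimethoxyphenyl)-4-hydroxy-2,6-dimethoxy-4H-naphthalen-1-one (racemic, one enantiomer drawn) | COC1=C[C@H](O)c2cc(OC)cc(-c3ccc(OC)c(OC)c3)c2C1=O | intermediate
18 | 8-(3,4-dimethoxyphenyl)-2,6-dimethoxynaphthalene-1,4-diol | COc1cc(O)c2cc(OC)cc(-c3ccc(OC)c(OC)c3)c2c1O | intermediate
19 | 8-(3,4-dimethoxyphenyl)-2,6-dimethoxynaphthalene-1,4-dione (CNP0128574.0) | COC1=CC(=O)c2cc(OC)cc(-c3ccc(OC)c(OC)c3)c2C1=O | target

## Step count and least certain steps

Total step count: 8. Longest linear sequence: 8 steps, from 1 to 19; compounds 4, 8 and 11 enter in single operations.

Step 7 (key step). What may go wrong: arrest of the catalyst by exchange at the methoxy-substituted alkene, slow loading next to the bulky silyloxy group so that intermolecular metathesis takes over, or hydride-mediated migration of the allylic double bond before ring closure. Tautomerization of the product toward its aromatic naphthol form would be harmless, because step 8 converges on the same hydroquinone. Fallback, from 10 back to 16, forming the same C2=C3 bond by olefination instead of metathesis: lithiated diethyl (methoxymethyl)phosphonate (n-BuLi, THF, −78 °C) is added to the lactone of 10 to give the beta-keto phosphonate F1 as its ring-chain mixture. Silylation with TBSCl and imidazole gives the silyl ether F2. Cleavage of its only alkene with OsO4 (cat.), NaIO4 and 2,6-lutidine in aqueous dioxane gives the aldehyde F3. An intramolecular Horner–Wadsworth–Emmons reaction (LiCl, i-Pr2NEt, MeCN) then closes ring B and delivers 16.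

Step 5. What may go wrong: proton abstraction by the strongly basic vinyllithium at the benzylic, allylic C–H of the lactone, with migration of the double bond into conjugation, or a second addition if the lactolate opens before the quench. A product that sits almost wholly as the closed lactol would also make the silylation of step 6 sluggish. Fallback, from 10 back to 15, bypassing steps 5 and 6: the lactone is opened with the non-basic aluminium amide made from Me(MeO)NH·HCl and Me3Al in CH2Cl2 to give the hydroxy Weinreb amide F4. This is silylated at once (TBSCl, imidazole, DMF) to the silyl ether F5, which can neither relactonize nor form a hemiketal. Addition of 12 (prepared from 11 as in step 5) then gives a chelated tetrahedral adduct that releases ketone 15 only on work-up.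

Step 4. What may go wrong: acid-promoted ionization of the benzylic, allylic carbinol during lactonization, leading to 1,3-transposition of the hydroxyl or to migration of the vinyl double bond into conjugation. Fallback, from 7 back to 10, removing the amide before the carbinol exists: heating 7 in aqueous HCl and dioxane should hydrolyse the amide with anchimeric help from the neighbouring aldehyde hydrate and give the hydroxyphthalide F6, the ring tautomer of the formyl acid. Compound 8 (2.2 equiv, THF, −78 to 0 °C) then adds to the open formyl carboxylate, and the resulting gamma-hydroxy acid lactonizes to 10 on mild acidification at room temperature, with no heating in acid.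

Step 8. What may go wrong: displacement of the C2 methoxy group by hydroxide or fluoride once quinone is present in a basic medium, or oxidative coupling of the free, electron-rich hydroquinone. Fallback, from 16 back to 19, with no fluoride and no free hydroquinone: a catalytic amine base (Et3N, CH2Cl2, rt) tautomerizes 16 to the silyl naphthol F7. PhI(OAc)2 in aqueous MeCN at 0 °C then oxidizes this para-silyloxy naphthol directly to the quinone 19 with loss of the silyl group, a known oxidative desilylation of hydroquinone monosilyl ethers.

## Further compounds

F1 | step 7 | diethyl {2-[2-(3,4-dimethoxyphenyl)-6-(1-hydroxyallyl)-4-methoxyphenyl]-1-methoxy-2-oxoethyl}phosphonate (racemic, both epimers at the phosphonate carbon) | CCOP(=O)(OCC)C(OC)C(=O)c1c(-c2ccc(OC)c(OC)c2)cc(OC)cc1[C@@H](O)C=C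
F2 | step 7 | diethyl {2-[2-(1-(tert-butyldimethylsilyloxy)allyl)-6-(3,4-dimethoxyphenyl)-4-methoxyphenyl]-1-methoxy-2-oxoethyl}phosphonate (racemic, both epimers at the phosphonate carbon) | CCOP(=O)(OCC)C(OC)C(=O)c1c(-c2ccc(OC)c(OC)c2)cc(OC)cc1[C@@H](O[Si](C)(C)C(C)(C)C)C=C
F3 | step 7 | diethyl {2-[2-(1-(tert-butyldimethylsilyloxy)-2-oxoethyl)-6-(3,4-dimethoxyphenyl)-4-methoxyphenyl]-1-methoxy-2-oxoethyl}phosphonate (racemic, both epimers at the phosphonate carbon) | CCOP(=O)(OCC)C(OC)C(=O)c1c(-c2ccc(OC)c(OC)c2)cc(OC)cc1[C@@H](O[Si](C)(C)C(C)(C)C)C=O
F4 | step 5 | 2-(3,4-dimethoxyphenyl)-6-(1-hydroxyallyl)-N,4-dimethoxy-N-methylbenzamide (racemic, one enantiomer drawn) | CON(C)C(=O)c1c(-c2ccc(OC)c(OC)c2)cc(OC)cc1[C@@H](O)C=C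
F5 | step 5 | 2-[1-(tert-butyldimethylsilyloxy)allyl]-6-(3,4-dimethoxyphenyl)-N,4-dimethoxy-N-methylbenzamide (racemic, one enantiomer drawn) | CON(C)C(=O)c1c(-c2ccc(OC)c(OC)c2)cc(OC)cc1[C@@H](O[Si](C)(C)C(C)(C)C)C=C
F6 | step 4 | 7-(3,4-dimethoxyphenyl)-3-hydroxy-5-methoxy-3H-isobenzofuran-1-one (racemic hemiacetal) | O=C1OC(O)c2cc(OC)cc(-c3ccc(OC)c(OC)c3)c21
F7 | step 8 | 4-(tert-butyldimethylsilyloxy)-8-(3,4-dimethoxyphenyl)-2,6-dimethoxynaphthalen-1-ol | COc1cc(O[Si](C)(C)C(C)(C)C)c2cc(OC)cc(-c3ccc(OC)c(OC)c3)c2c1O
A1 | alternative 1 | 1-(3,4-dimethoxyphenyl)-5,7,8-trimethoxy-2-benzopyran-3-one | COC1=CC(OC)=C(OC)C2=C(c3ccc(OC)c(OC)c3)OC(=O)C=C12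
A2 | alternative 1 | methoxyacetylene | C#COC
A3 | alternative 1 | 8-(3,4-dimethoxyphenyl)-1,2,4,6-tetramethoxynaphthalene | COc1cc(OC)c2cc(OC)cc(-c3ccc(OC)c(OC)c3)c2c1OC
A4 | alternative 2 | (S)-1-(3,4-dimethoxyphenyl)-4-methoxyocta-1,7-diyne-3,6-dione | COc1ccc(C#CC(=O)[C@@H](OC)CC(=O)C#C)cc1OC
A5 | alternative 2 | (S)-8-(3,4-dimethoxyphenyl)-2,6-dimethoxy-2,3-dihydronaphthalene-1,4-dione | CO[C@H]1CC(=O)c2cc(OC)cc(-c3ccc(OC)c(OC)c3)c2C1=O
A6 | alternative 3 | 1,2,4,6-tetramethoxy-8-[(E)-2-nitrovinyl]naphthalene | COc1cc(OC)c2cc(OC)cc(/C=C/[N+](=O)[O-])c2c1OC
A7 | alternative 3 | 2,3-dimethoxybuta-1,3-diene | C=C(OC)C(=C)OC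
A8 | alternative 3 | trans-1,2-dimethoxy-4-nitro-5-(3,5,7,8-tetramethoxynaphthalen-1-yl)cyclohexene (racemic, one enantiomer drawn) | COC1=C(OC)C[C@@H]([N+](=O)[O-])[C@H](c2cc(OC)cc3c(OC)cc(OC)c(OC)c23)C1
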